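## Analysis of the target

Huanglongmycin D (14) has no stereocentre. It is a benzophenone in which ring B is a symmetric 2,6-dihydroxyphenyl group and ring A is a benzoic acid with five contiguous substituents. Numbered as the benzoic acid, ring A carries CO2H at C1, the aroyl group at C2, OH at C3, acetyl at C4 and CH2CO2H at C5 (C7 is the benzylic carbon and C8 the carboxyl carbon of this side chain); only C6 bears hydrogen. The difficulty is regiochemical: every position of ring A but one is differentiated, and the diaryl ketone lies between two ortho substituents on each ring, so an aryl–acyl bond formation at that carbonyl is unattractive. The functional groups also react with each other: the C4 acetyl and the C5 acetic acid can condense to a naphthalenediol, the 2-aroylbenzoic acid can close to a hydroxyphthalide, and the three phenols are oxidisable, so phenols and acids are best released last. The plan rests on the polyketide pattern of ring A: the aroyl carbonyl, C2, C3 with its oxygen, C4 and the acetyl carbonyl form a 1,3,5-triketone held as its enol, so C2–C3–C4 is a three-carbon unit that is nucleophilic at both ends. The other three ring carbons are complementary: C5 is at the ketone oxidation level, C1 is β to it and bears the carboxyl group, and C6 is the CH between them, which is the pattern of a 4-oxoalk-2-ynoate.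

## Retrosynthetic reasoning

From 14 back to 12 only protecting groups are put on. The C1 carboxyl is carried as the methyl ester that the acceptor fragment brings in, and the two ring B phenols as the methyl ethers of the purchasable acetophenone 1. Both ethers lie ortho to the diaryl ketone, where a boron Lewis acid cleaves an aryl methyl ether most easily (13 from 12), and the ester is hydrolysed last (14 from 13). No carbon–carbon bond is touched once ring A exists.

12 is traced to 11 and then 10 by changing two spectator groups. In 10 the acetyl group is a dioxolane and C8 is a silyl-protected primary alcohol. Both serve the ring-forming step: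
- With the acetyl carbonyl masked, C4 is activated by one carbonyl only and cannot compete with C2 for the alkyne.
- With C8 at the alcohol level, C7 is a simple ketone α-methylene in the acceptor. Had C8 been an ester during the annulation, C7 would have been a second doubly activated methylene, about as acidic as C2 and placed to close a six-membered ring onto the C3 carbonyl.
- The cyclic ketal is preferred to an acyclic one because a β-keto dialkyl ketal loses alcohol easily on enolisation, whereas opening of a dioxolane is reversible.

The price is one oxidation (12 from 11) after the acidic unmasking (11 from 10).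

Ring A of 10 is cut at C1–C2 and C4–C5, the two bonds that join the nucleophilic unit C2–C3–C4 to the electrophilic unit C5–C6–C1. This gives diketone 3 and ynone 7. A cut at the diaryl ketone would require forming the most hindered bond of the molecule; this cut leaves that ketone intact inside 3 and delivers all five substituents and the aromatic oxidation level in one step. The forward reaction has to add C2 of 3 to the ester-bearing alkyne carbon of 7, close C4 onto the C5 ketone, dehydrate and enolise to the phenol.

3 is cut at C2–C3, between the methyl ketone 1 as nucleophile and the ketal ester 2 as acyl donor. The reverse polarity would need a 2,6-disubstituted aroyl electrophile, which is hindered; here the hindered carbonyl only has to enolise.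

7 is cut at C5–C6: the acetylide of 4 adds to aldehyde 5 to give 6, which is then oxidised. Routes through an activated alkynoic acid derivative were avoided because nucleophilic activators add to such electron-poor alkynes; in the chosen sequence the alkyne meets only a base at low temperature and a neutral oxidant.

## Alternatives that were turned down

Alternative 1: Ring A is cut at all three alternating bonds, C1–C2, C3–C4 and C5–C6, and assembled from three alkynes. The alkynes are tied together twice in triyne A2, by a propiolate ester of the propargylic alcohol that carries the 2,6-dimethoxyphenyl group and by a diisopropylsilyl ether. RhCl(PPh3)3 would cyclotrimerise A2 to the tricyclic phthalide–benzoxasilole A1.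
- For: the tethers fix every ring position, so there is no competition between cyclisation modes; on regiochemical certainty this is stronger than the chosen route.
- Against: none of the three oxygenated positions arrives at its final oxidation level. The C–Si bond must be oxidised to the C3 phenol (Tamao–Fleming oxidation at a di-ortho-substituted arylsilane), the secondary benzylic ether to the acetyl group, and the phthalide C–H to the diaryl ketone. Two stereocentres are made only to be destroyed, and A2 needs a long linear sequence and contains a propiolate ester and a but-3-ynoate, both base-sensitive.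
- Comparison: the chosen route is less controlled in its key step but uses two short fragments and gives a product that needs one oxidation and deprotections only.

Alternative 2: Ring A is kept and cut at C4–acetyl and C5–C7. CsF would release the C4–C5 aryne from the ortho-silyl aryl triflate A4, and the aryne would insert into the C2–C3 bond of methyl acetoacetate A5 to give A3.
- For: the C3 methoxy group directs the enolate carbon to C5 and the aryl anion to C4, which is the required orientation, and both side chains arrive at their final oxidation level. On these two points it is as strong as or stronger than the chosen route, which needs a later side-chain oxidation.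
- Against: A4 is itself a pentasubstituted benzene that already contains the hindered diaryl ketone, the ester, an ether, a silyl group and a triflate. The difficult part of the target is therefore moved into the precursor, which needs a hindered aryl–acyl union and several directed metalations.
- Comparison: the chosen route builds ring A and places the aroyl group in the same step from acetophenone 1, at the cost of a less predictable ring closure.

Alternative 3: Ring A is made as a cyclohexane-1,3-dione by cutting C6–C1 and C2–C3. The dianion of A5 (LiN(iPr)2, two equivalents) would add through its terminal carbon to the aroylacrylate A7 at the carbon β to the aryl ketone, and NaOMe would then close the ketone enolate onto the methyl ester to give A6.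
- For: classical enolate chemistry with cheap reagents, the hindered ketone again comes from an acetophenone, and the Claisen ring closure has only one sensible direction. On reliability of the ring closure it is at least as strong as the chosen route.
- Against: A6 lacks the acetyl group, has oxygen instead of carbon at C5 and is two oxidation levels below the arene. It would need C-acylation at C4, replacement of the C5 oxygen by the acetate carbon with differentiation of the C3 and C5 carbonyls, and a dehydrogenation, each with selectivity questions of its own.
- Comparison: the chosen route reaches the fully substituted arene in one step from the fragments and has the shorter sequence.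

Key step: step 4

Assumption: compounds 1, 2, 4 and 5 are purchasable and are used as bought.

## Route

Step 1
Reactants: 1 2',6'-dimethoxyacetophenone; 2 ethyl 2-(2-methyl-1,3-dioxolan-2-yl)acetate
Product: 3 1-(2,6-dimethoxyphenyl)-4-(2-methyl-1,3-dioxolan-2-yl)butane-1,3-dione
Conditions: NaH (3 equiv), THF, 0 °C to reflux; then AcOH, 0 °C
Reagents that add atoms: none
Why: Crossed Claisen condensation: the sodium enolate of methyl ketone 1 is acylated by the unhindered ester 2, and deprotonation of the product β-diketone by excess NaH drives the equilibrium. The hindered aryl ketone cannot act as the electrophile and the dioxolane is inert to base.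

Step 2
Reactants: 4 methyl propiolate; 5 3-[(tert-butyldimethylsilyl)oxy]propanal
Product: 6 methyl 6-[(tert-butyldimethylsilyl)oxy]-4-hydroxyhex-2-ynoate (racemic)
Conditions: LiN(SiMe3)2, THF, −78 °C; then 5; NH4Cl aq
Reagents that add atoms: none
Why: Addition of a lithium acetylide to an aldehyde: methyl propiolate is deprotonated at −78 °C and adds 1,2 to the unhindered aldehyde faster than it decomposes. The new carbinol carbon is racemic and becomes a carbonyl in step 3.

Step 3
Reactants: 6 methyl 6-[(tert-butyldimethylsilyl)oxy]-4-hydroxyhex-2-ynoate
Product: 7 methyl 6-[(tert-butyldimethylsilyl)oxy]-4-oxohex-2-ynoate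
Conditions: Dess–Martin periodinane, CH2Cl2, 0 °C to rt
Reagents that add atoms: none
Why: Dess–Martin oxidation of a secondary propargylic alcohol to the ynone under neutral, non-aqueous conditions; the doubly activated alkyne meets no nucleophile stronger than acetic acid and the silyl ether is untouched.

Step 4
Reactants: 3 1-(2,6-dimethoxyphenyl)-4-(2-methyl-1,3-dioxolan-2-yl)butane-1,3-dione; 7 methyl 6-[(tert-butyldimethylsilyl)oxy]-4-oxohex-2-ynoate
Product: 10 methyl 5-{2-[(tert-butyldimethylsilyl)oxy]ethyl}-2-(2,6-dimethoxybenzoyl)-3-hydroxy-4-(2-methyl-1,3-dioxolan-2-yl)benzoate, via Michael adduct 8 (not isolated), via aldol adduct 9 (not isolated)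
Conditions: Cs2CO3 (0.3 equiv), 4 Å MS, MeCN, 0 °C to rt, 7 added slowly; then 60 °C
Reagents that add atoms: none
Why: The closest known reaction type is the base-mediated Michael–aldol benzannulation of an active-methylene ketone with an ynone, applied here to a new pair of partners. Cs2CO3 deprotonates 3 at C2, the only carbon in either partner that lies between two carbonyl groups, and this enolate adds to the ester-bearing alkyne carbon of 7, which is β to the ketone, the stronger acceptor group; this forms C1–C2 and gives 8. The anion of 8 is delocalised from C2 through C1=C6 to the C5 oxygen, so the alkene isomers interconvert and the geometry with C2 and C5 on the same side is available. Proton transfer gives the C3/C4 enolate, which closes on the C5 ketone in a 6-(enolendo)-exo-trig aldol addition (C4–C5, ring A, 9); E1cB dehydration and enolisation of the C3 carbonyl then give phenol 10 irreversibly. The first selectivity needed, the site of the Michael attack, is secured by the acidity of C2 and the ketone-directed polarisation of the alkyne. The critical selectivity is the direction of the aldol, since C7 of the acceptor could attack the C3 carbonyl instead: because C8 is a silyl ether and the acetyl a ketal, C4 and C7 are both simple ketone α-methylenes, and the choice falls to the electrophile, where C5 is an unhindered enone carbonyl while C3 lies between the fully substituted C2 and the neopentyl-type C4. O-Cyclisation of an enol oxygen onto C5 gives only a hemiketal that reverts, whereas C-closure leads on to the arene. No stereocentre survives, as those of 8 and 9 are lost on aromatisation.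

Step 5
Reactants: 10 methyl 5-{2-[(tert-butyldimethylsilyl)oxy]ethyl}-2-(2,6-dimethoxybenzoyl)-3-hydroxy-4-(2-methyl-1,3-dioxolan-2-yl)benzoate
Product: 11 methyl 4-acetyl-2-(2,6-dimethoxybenzoyl)-3-hydroxy-5-(2-hydroxyethyl)benzoate
Conditions: 1 M HCl, THF, rt
Reagents that add atoms: water, O
Why: Acid-catalysed hydrolysis of the dioxolane (assisted by the ortho phenol) and of the primary silyl ether in one operation; esters, aryl ethers and ketones are stable. 11 may sit partly as its cyclic hemiketal, which reopens under the conditions of step 6.

Step 6
Reactants: 11 methyl 4-acetyl-2-(2,6-dimethoxybenzoyl)-3-hydroxy-5-(2-hydroxyethyl)benzoate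
Product: 12 2-[2-acetyl-4-(2,6-dimethoxybenzoyl)-3-hydroxy-5-(methoxycarbonyl)phenyl]acetic acid
Conditions: CrO3, H2SO4, H2O, acetone, 0 °C
Reagents that add atoms: water, O
Why: Jones oxidation of a primary alcohol to the carboxylic acid through the aldehyde hydrate. The hydrogen-bonded, acyl-substituted phenol and the acylated dimethoxyarene are electron-poor enough to resist chromic acid at 0 °C, and the aldehyde stage should be passed too quickly to condense with the acetyl group.

Step 7
Reactants: 12 2-[2-acetyl-4-(2,6-dimethoxybenzoyl)-3-hydroxy-5-(methoxycarbonyl)phenyl]acetic acid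
Product: 13 2-[2-acetyl-4-(2,6-dihydroxybenzoyl)-3-hydroxy-5-(methoxycarbonyl)phenyl]acetic acid
Conditions: BBr3 (excess), CH2Cl2, −78 °C to rt; H2O
Reagents that add atoms: none
Why: Lewis acid cleavage of aryl methyl ethers with BBr3; both ethers are ortho to the diaryl ketone, which chelates boron and speeds their cleavage. Any methyl ester cleaved at the same time converges in step 8.

Step 8
Reactants: 13 2-[2-acetyl-4-(2,6-dihydroxybenzoyl)-3-hydroxy-5-(methoxycarbonyl)phenyl]acetic acid
Product: 14 huanglongmycin D, 4-acetyl-5-(carboxymethyl)-2-(2,6-dihydroxybenzoyl)-3-hydroxybenzoic acid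
Conditions: LiOH, THF/H2O (degassed), rt to 40 °C; then 1 M HCl
Reagents that add atoms: lithium hydroxide, [Li+].[OH-]
Why: Saponification of the remaining methyl benzoate, then acidification; nothing else in 13 is base-labile at this temperature and the phenoxides are kept from air.

## Compound list

1 | 1-(2,6-dimethoxyphenyl)ethan-1-one (2',6'-dimethoxyacetophenone) | COc1cccc(OC)c1C(C)=O | starting material
2 | ethyl 2-(2-methyl-1,3-dioxolan-2-yl)acetate | CCOC(=O)CC1(C)OCCO1 | starting material
3 | 1-(2,6-dimethoxyphenyl)-4-(2-methyl-1,3-dioxolan-2-yl)butane-1,3-dione | COc1cccc(OC)c1C(=O)CC(=O)CC1(C)OCCO1 | intermediate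
4 | methyl prop-2-ynoate (methyl propiolate) | COC(=O)C#C | starting material
5 | 3-[(tert-butyldimethylsilyl)oxy]propanal | CC(C)(C)[Si](C)(C)OCCC=O | starting material
6 | methyl 6-[(tert-butyldimethylsilyl)oxy]-4-hydroxyhex-2-ynoate (racemic) | COC(=O)C#CC(O)CCO[Si](C)(C)C(C)(C)C | intermediate
7 | methyl 6-[(tert-butyldimethylsilyl)oxy]-4-oxohex-2-ynoate | COC(=O)C#CC(=O)CCO[Si](C)(C)C(C)(C)C | intermediate
8 | Michael adduct, formed in the flask: methyl 6-[(tert-butyldimethylsilyl)oxy]-2-[1-(2,6-dimethoxyphenyl)-4-(2-methyl-1,3-dioxolan-2-yl)-1,3-dioxobutan-2-yl]-4-oxohex-2-enoate (racemic, interconverting alkene isomers) | COC(=O)C(=CC(=O)CCO[Si](C)(C)C(C)(C)C)C(C(=O)CC1(C)OCCO1)C(=O)c1c(OC)cccc1OC | intermediate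
9 | aldol adduct, formed in the flask: methyl 3-{2-[(tert-butyldimethylsilyl)oxy]ethyl}-6-(2,6-dimethoxybenzoyl)-3-hydroxy-4-(2-methyl-1,3-dioxolan-2-yl)-5-oxocyclohex-1-ene-1-carboxylate (mixture of diastereomers) | COC(=O)C1=CC(O)(CCO[Si](C)(C)C(C)(C)C)C(C2(C)OCCO2)C(=O)C1C(=O)c1c(OC)cccc1OC | intermediate
10 | methyl 5-{2-[(tert-butyldimethylsilyl)oxy]ethyl}-2-(2,6-dimethoxybenzoyl)-3-hydroxy-4-(2-methyl-1,3-dioxolan-2-yl)benzoate | COC(=O)c1cc(CCO[Si](C)(C)C(C)(C)C)c(C2(C)OCCO2)c(O)c1C(=O)c1c(OC)cccc1OC | intermediate
11 | methyl 4-acetyl-2-(2,6-dimethoxybenzoyl)-3-hydroxy-5-(2-hydroxyethyl)benzoate | COC(=O)c1cc(CCO)c(C(C)=O)c(O)c1C(=O)c1c(OC)cccc1OC | intermediate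
12 | 2-[2-acetyl-4-(2,6-dimethoxybenzoyl)-3-hydroxy-5-(methoxycarbonyl)phenyl]acetic acid | COC(=O)c1cc(CC(=O)O)c(C(C)=O)c(O)c1C(=O)c1c(OC)cccc1OC | intermediate
13 | 2-[2-acetyl-4-(2,6-dihydroxybenzoyl)-3-hydroxy-5-(methoxycarbonyl)phenyl]acetic acid | COC(=O)c1cc(CC(=O)O)c(C(C)=O)c(O)c1C(=O)c1c(O)cccc1O | intermediate
14 | huanglongmycin D, 4-acetyl-5-(carboxymethyl)-2-(2,6-dihydroxybenzoyl)-3-hydroxybenzoic acid | CC(=O)c1c(CC(=O)O)cc(C(=O)O)c(C(=O)c2c(O)cccc2O)c1O | target

## Step count and least certain steps

Total: 8 steps. Longest linear sequence: 7 steps (steps 2 to 8, from 4 and 5 to 14).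

Step 4 (key step). Three processes are most likely to go wrong. The first is ring closure in the opposite sense, by enolisation at C7 and aldol addition to the C3 carbonyl, which would give an isomeric phenol. The second is stalling at the Michael adduct, because the C4–C5 closure brings the bulky ketal carbon next to a new tertiary carbinol. The third is base-induced loss of silanol from the β-silyloxy ketone. The fallback sets out from 3 and returns at 11. It uses a donor in which both ring-forming carbons are doubly activated and an acceptor whose ketone has no α-hydrogen. Mild hydrolysis of the ketal of 3 (pyridinium p-toluenesulfonate, wet acetone) gives 1-(2,6-dimethoxyphenyl)hexane-1,3,5-trione F1. Lithiation of tert-butyl(but-3-yn-1-yloxy)dimethylsilane (nBuLi, THF, −78 °C) and addition to excess dimethyl oxalate gives methyl 6-[(tert-butyldimethylsilyl)oxy]-2-oxohex-3-ynoate F2. Under Cs2CO3 the less hindered C4 of F1 adds to the alkyne carbon of F2 that is β to the ketone (forming C4–C5), and C2 then condenses with the keto ester carbonyl (forming C1–C2). This gives methyl 4-acetyl-5-{2-[(tert-butyldimethylsilyl)oxy]ethyl}-2-(2,6-dimethoxybenzoyl)-3-hydroxybenzoate F3, and 1 M HCl in THF removes the silyl group to give 11. Closure through the acceptor is impossible in this pairing; its own weak point is that the order of attack by C4 and C2 rests only on the steric difference between the acetyl and the 2,6-dimethoxybenzoyl ends.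

Step 1. Proton transfer to the ester may compete with acylation of the slowly reacting, hindered ketone enolate, leading to self-condensation of 2 or ring-opening elimination of the ketal from the ester enolate. The fallback sets out from 1 and 2 and returns at 3, replacing the acylation by an aldol addition and an oxidation. Reduction of 2 with iBu2AlH (CH2Cl2, −78 °C) gives 2-(2-methyl-1,3-dioxolan-2-yl)acetaldehyde F4. The lithium enolate of 1 (LiN(iPr)2, THF, −78 °C) adds to F4 to give racemic 1-(2,6-dimethoxyphenyl)-3-hydroxy-4-(2-methyl-1,3-dioxolan-2-yl)butan-1-one F5, and Dess–Martin oxidation of F5 gives 3.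

Step 3. The ynone may decompose during oxidation and isolation, by conjugate addition of acetic acid or water to the doubly activated alkyne, β-elimination of silanol, or oligomerisation. The fallback sets out from 6 and 3 and returns at 10. The ynone is not made as a discrete compound: alcohol 6 serves as the annulation partner and is oxidised with activated MnO2 in the presence of 3 and Cs2CO3, so that 7 is consumed by the Michael addition as it forms (tandem oxidation–conjugate addition).

Step 6. The transient arylacetaldehyde may condense with the neighbouring acetyl group (closure to a naphthol), or the phenol may be degraded by the acidic chromium oxidant. The fallback sets out from 10 and returns at 12; the side chain is oxidised while the acetyl group is still masked. Bu4NF (THF, 0 °C) removes only the silyl group to give methyl 2-(2,6-dimethoxybenzoyl)-3-hydroxy-5-(2-hydroxyethyl)-4-(2-methyl-1,3-dioxolan-2-yl)benzoate F6. Dess–Martin oxidation gives the aldehyde methyl 2-(2,6-dimethoxybenzoyl)-3-hydroxy-4-(2-methyl-1,3-dioxolan-2-yl)-5-(2-oxoethyl)benzoate F7. Pinnick oxidation (NaClO2, NaH2PO4, 2-methylbut-2-ene, tBuOH/H2O) gives 2-[4-(2,6-dimethoxybenzoyl)-3-hydroxy-5-(methoxycarbonyl)-2-(2-methyl-1,3-dioxolan-2-yl)phenyl]acetic acid F8, and 1 M HCl in THF then hydrolyses the ketal to give 12.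

## Further compounds

F1 | step 4 | 1-(2,6-dimethoxyphenyl)hexane-1,3,5-trione | COc1cccc(OC)c1C(=O)CC(=O)CC(C)=O
F2 | step 4 | methyl 6-[(tert-butyldimethylsilyl)oxy]-2-oxohex-3-ynoate | COC(=O)C(=O)C#CCCO[Si](C)(C)C(C)(C)C
F3 | step 4 | methyl 4-acetyl-5-{2-[(tert-butyldimethylsilyl)oxy]ethyl}-2-(2,6-dimethoxybenzoyl)-3-hydroxybenzoate | COC(=O)c1cc(CCO[Si](C)(C)C(C)(C)C)c(C(C)=O)c(O)c1C(=O)c1c(OC)cccc1OC
F4 | step 1 | 2-(2-methyl-1,3-dioxolan-2-yl)acetaldehyde | CC1(CC=O)OCCO1
F5 | step 1 | 1-(2,6-dimethoxyphenyl)-3-hydroxy-4-(2-methyl-1,3-dioxolan-2-yl)butan-1-one (racemic) | COc1cccc(OC)c1C(=O)CC(O)CC1(C)OCCO1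
F0 | step 3 | none | none
F6 | step 6 | methyl 2-(2,6-dimethoxybenzoyl)-3-hydroxy-5-(2-hydroxyethyl)-4-(2-methyl-1,3-dioxolan-2-yl)benzoate | COC(=O)c1cc(CCO)c(C2(C)OCCO2)c(O)c1C(=O)c1c(OC)cccc1OC
F7 | step 6 | methyl 2-(2,6-dimethoxybenzoyl)-3-hydroxy-4-(2-methyl-1,3-dioxolan-2-yl)-5-(2-oxoethyl)benzoate | COC(=O)c1cc(CC=O)c(C2(C)OCCO2)c(O)c1C(=O)c1c(OC)cccc1OC
F8 | step 6 | 2-[4-(2,6-dimethoxybenzoyl)-3-hydroxy-5-(methoxycarbonyl)-2-(2-methyl-1,3-dioxolan-2-yl)phenyl]acetic acid | COC(=O)c1cc(CC(=O)O)c(C2(C)OCCO2)c(O)c1C(=O)c1c(OC)cccc1OC
A1 | alternative 1 | tricyclic phthalide–benzoxasilole with the 2,6-dimethoxyphenyl group and the CH2CO2Me side chain (mixture of diastereomers) | O=C1OC(c2c(OC)cccc2OC)c3c1cc(CC(=O)OC)c4c3[Si](C(C)C)(C(C)C)OC4C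
A2 | alternative 1 | methyl 5-({[3-(2,6-dimethoxyphenyl)-3-(prop-2-ynoyloxy)prop-1-yn-1-yl]di(propan-2-yl)silyl}oxy)hex-3-ynoate (mixture of diastereomers) | C#CC(=O)OC(C#C[Si](C(C)C)(C(C)C)OC(C)C#CCC(=O)OC)c1c(OC)cccc1OC
A3 | alternative 2 | methyl 4-acetyl-2-(2,6-dimethoxybenzoyl)-3-methoxy-5-(2-methoxy-2-oxoethyl)benzoate | COC(=O)Cc1cc(C(=O)OC)c(C(=O)c2c(OC)cccc2OC)c(OC)c1C(C)=O
A4 | alternative 2 | methyl 2-(2,6-dimethoxybenzoyl)-3-methoxy-5-{[(trifluoromethyl)sulfonyl]oxy}-4-(trimethylsilyl)benzoate | COC(=O)c1cc(OS(=O)(=O)C(F)(F)F)c([Si](C)(C)C)c(OC)c1C(=O)c1c(OC)cccc1OC
A5 | alternative 2 | methyl acetoacetate | COC(=O)CC(C)=O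
A6 | alternative 3 | (±)-trans tert-butyl 2-(2,6-dimethoxybenzoyl)-3,5-dioxocyclohexane-1-carboxylate (one enantiomer drawn) | CC(C)(C)OC(=O)[C@@H]1CC(=O)CC(=O)[C@H]1C(=O)c1c(OC)cccc1OC
A7 | alternative 3 | tert-butyl (E)-4-(2,6-dimethoxyphenyl)-4-oxobut-2-enoate | CC(C)(C)OC(=O)/C=C/C(=O)c1c(OC)cccc1OC
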